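**Retrosynthetic overview**

- Feature: C13 (CHOAc) and C14 (lactone O–CH) are adjacent carbons of the 14-membered carbocycle (C1–C14), and the lactone carbonyl C16 lies γ to O14 through C1–C15. One carbonyl coupling at C13–C14 can therefore deliver the carbocycle and the trans-fused γ-lactone (O14–C16) together.
- Endgame: the acetate and the exocyclic C15 methylene are taken off to leave the 13-hydroxy γ-lactone.
- Key disconnection: C13–C14 and O14–C16 are opened to an acyclic epoxy dialdehyde methyl ester (C14 aldehyde, C13 enal, C16 ester). Forward, SmI2 pinacol coupling is followed by lactonisation of the C14 alkoxide in the same flask.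
- Precursor: cut at C1–C2 into a succinate imide (C14, C1, C15, C16; an oxazolidinone sets C1) and an epoxy triflate made from (2E,6E)-farnesol, which supplies C2–C13 with both E-alkenes in one piece. The C13 oxygen comes from SeO2 allylic oxidation and the 3,4-epoxide from hydroxyl-directed Sharpless epoxidation, so regioselectivity among the three alkenes is not an issue.
- Ring order: oxirane (step 5), then carbocycle and γ-lactone in one operation (step 12).

Key step: step 12

Remark: cembrane numbering is used for every intermediate (ring C1–C14; C15 lactone α-carbon; C16 lactone carbonyl), and commercial (2E,6E)-farnesol is taken as the isomerically pure E,E alcohol.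

**Route**

Step 1
Reactants: 1 (2E,6E)-farnesol
Product: 2 (2E,6E)-farnesyl acetate
Conditions: Ac2O, pyridine, DMAP (cat.), CH2Cl2, 0 °C to rt
Reagents that add atoms: acetic anhydride CC(=O)OC(C)=O
Why: DMAP-catalysed O-acetylation (nucleophilic acyl substitution) masks the primary allylic alcohol and deactivates the neighbouring alkene toward the allylic oxidation that follows.

Step 2
Reactants: 2 (2E,6E)-farnesyl acetate
Product: 3 (2E,6E,10E)-12-hydroxyfarnesyl acetate
Conditions: SeO2 (cat.), t-BuOOH, salicylic acid (cat.), CH2Cl2, 0 °C to rt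
Reagents that add atoms: tert-butyl hydroperoxide CC(C)(C)OO (oxygen relayed by the catalyst selenium dioxide O=[Se]=O)
Why: Riley-type allylic oxidation (ene reaction with SeO2, then [2,3]-sigmatropic shift) should attack the most electron-rich, terminal trisubstituted alkene at its E-methyl group and give the (E)-allylic alcohol that becomes C13.

Step 3
Reactants: 3 (2E,6E,10E)-12-hydroxyfarnesyl acetate
Product: 4 (2E,6E,10E)-12-(tert-butyldimethylsilyloxy)farnesyl acetate
Conditions: TBSCl, imidazole, DMF, 0 °C to rt
Reagents that add atoms: tert-butyldimethylsilyl chloride CC(C)(C)[Si](C)(C)Cl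
Why: Silylation of the primary alcohol gives an ether that should survive methanolysis, epoxidation, enolate alkylation, thiolysis and the palladium-catalysed reduction.

Step 4
Reactants: 4 (2E,6E,10E)-12-(tert-butyldimethylsilyloxy)farnesyl acetate
Product: 5 (2E,6E,10E)-12-(tert-butyldimethylsilyloxy)farnesol
Conditions: K2CO3, MeOH, 0 °C
Reagents that add atoms: none
Why: Base-catalysed transesterification removes only the acetate and frees the allylic alcohol that directs the epoxidation.

Step 5
Reactants: 5 (2E,6E,10E)-12-(tert-butyldimethylsilyloxy)farnesol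
Product: 6 (2S,3S)-epoxy alcohol [(2S,3S)-3-[(3E,7E)-9-(tert-butyldimethylsilyloxy)-4,8-dimethylnona-3,7-dienyl]-3-methyloxiran-2-yl]methanol
Conditions: Ti(OiPr)4 (cat.), L-(+)-diethyl tartrate (cat.), t-BuOOH, 4 Å molecular sieves, CH2Cl2, −20 °C
Reagents that add atoms: tert-butyl hydroperoxide CC(C)(C)OO
Why: Katsuki–Sharpless asymmetric epoxidation is hydroxyl-directed, so of the three trisubstituted alkenes only the allylic-alcohol alkene (C3=C4) reacts, and the L-(+)-tartrate ligand delivers oxygen to the face that gives the (2S,3S)-epoxy alcohol, which is the 3S,4S epoxide of the target.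

Step 6
Reactants: 7 (S)-4-benzyloxazolidin-2-one; 8 methyl 4-chloro-4-oxobutanoate (acid chloride of monomethyl succinate)
Product: 9 succinate imide methyl 4-[(4S)-4-benzyl-2-oxooxazolidin-3-yl]-4-oxobutanoate
Conditions: Et3N, DMAP (cat.), CH2Cl2, 0 °C to rt
Reagents that add atoms: none
Why: N-Acylation of the oxazolidinone by the acid chloride (nucleophilic acyl substitution) gives the imide that carries C14, C1, C15 and C16.

Step 7
Reactants: 6 (2S,3S)-epoxy alcohol; 9 succinate imide
Product: 12 C1-alkylated imide methyl (3S)-3-[(4S)-4-benzyl-2-oxooxazolidine-3-carbonyl]-4-[(2S,3S)-3-[(3E,7E)-9-(tert-butyldimethylsilyloxy)-4,8-dimethylnona-3,7-dienyl]-3-methyloxiran-2-yl]butanoate, via epoxy triflate 10 (not isolated), via sodium enolate 11 (not isolated)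
Conditions: 6, Tf2O, 2,6-lutidine, CH2Cl2, −78 °C (gives 10, filtered cold through a short pad in pentane and used at once); 9, NaN(SiMe3)2, THF, −78 °C (gives 11); 10 added, −78 to −40 °C
Reagents that add atoms: none
Why: Evans asymmetric alkylation, in which the base deprotonates only the more acidic imide α-position to give the chelated Z-enolate 11, which displaces the primary triflate of 10 by SN2 on the face opposite the benzyl group and so sets C1 as S, while the epoxide, secondary at the near carbon and fully substituted at the far one, should not be opened at this temperature.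

Step 8
Reactants: 12 C1-alkylated imide
Product: 13 S-ethyl thioester methyl (3S)-3-(ethylsulfanylcarbonyl)-4-[(2S,3S)-3-[(3E,7E)-9-(tert-butyldimethylsilyloxy)-4,8-dimethylnona-3,7-dienyl]-3-methyloxiran-2-yl]butanoate
Conditions: EtSH, n-BuLi, THF, 0 °C
Reagents that add atoms: ethanethiol CCS
Why: Thiolysis of the N-acyloxazolidinone by LiSEt (acyl substitution at the exocyclic imide carbonyl, the most electrophilic acyl group present) releases the auxiliary and distinguishes C14 (thioester) from C16 (methyl ester) without ever freeing a C14 alcohol, which would lactonise onto C16 or open the epoxide.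

Step 9
Reactants: 13 S-ethyl thioester
Product: 14 C14 aldehyde silyl ether methyl (3S)-3-formyl-4-[(2S,3S)-3-[(3E,7E)-9-(tert-butyldimethylsilyloxy)-4,8-dimethylnona-3,7-dienyl]-3-methyloxiran-2-yl]butanoate
Conditions: Et3SiH, 10% Pd/C, acetone, rt
Reagents that add atoms: none
Why: Fukuyama reduction (oxidative addition of the C–S bond to zerovalent palladium, then hydride transfer from the silane) should convert the thioester into the aldehyde under neutral conditions that leave the methyl ester, epoxide, silyl ether and trisubstituted alkenes alone and do not epimerise C1.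

Step 10
Reactants: 14 C14 aldehyde silyl ether
Product: 15 C14 aldehyde C13 alcohol methyl (3S)-3-formyl-4-[(2S,3S)-3-[(3E,7E)-9-hydroxy-4,8-dimethylnona-3,7-dienyl]-3-methyloxiran-2-yl]butanoate
Conditions: HF·pyridine, pyridine (excess), THF, 0 °C
Reagents that add atoms: none
Why: Fluoride cleavage of the primary allylic silyl ether in pyridine-buffered medium is expected to be mild enough for the epoxide, the ester and the α-branched aldehyde.

Step 11
Reactants: 15 C14 aldehyde C13 alcohol
Product: 16 epoxy dialdehyde ester methyl (3S)-3-formyl-4-[(2S,3S)-3-[(3E,7E)-4,8-dimethyl-9-oxonona-3,7-dienyl]-3-methyloxiran-2-yl]butanoate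
Conditions: MnO2 (activated, excess), CH2Cl2, rt; filtration
Reagents that add atoms: none
Why: MnO2 oxidises allylic alcohols selectively, so only C13 is taken to the (E)-enal, and the neutral filtration work-up delivers the sensitive dialdehyde ready for cyclisation.

Step 12
Reactants: 16 epoxy dialdehyde ester
Product: 18 13-hydroxy lactone (1S,3S,4S,7E,11E,13S,14S)-3,4-epoxy-13-hydroxycembra-7,11-dien-16,14-olide, via samarium diolate 17 (not isolated)
Conditions: SmI2 (5 equiv), THF, rt, 16 added by syringe pump (about 2 mM final); aq. NaHCO3 work-up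
Reagents that add atoms: none
Why: Electron transfer from divalent samarium to both aldehydes gives the C14 ketyl and the delocalised C13 ketyl, which join at C13–C14 (not at C11, because the oxygen-bound samarium centres hold the two carbonyl carbons together) to give the bridged diolate 17; the closest known reaction type is the low-valent-metal pinacol macrocyclisation of dialdehydes to 14-membered cembranoid 1,2-diols. The carbocycle closes by 14-exo-trig ketyl–carbonyl coupling, kept intramolecular by slow addition of 16 to excess SmI2 at high dilution, and the lactone then closes by 5-exo-trig acyl substitution of the C14 samarium alkoxide on the C16 methyl ester, which outruns the six-membered closure from O13 and so leaves only the C13 hydroxyl free. C14 is controlled by the C1 stereocentre: trivalent samarium chelated between the C14 ketyl oxygen and the C16 ester carbonyl exposes the face of C14 anti to the C2 chain, which gives the trans ring fusion (H1 and H14 anti). C13 is controlled by the samarium-bridged diolate, in which the ring carbons C12 and C1 should lie on opposite sides of the five-membered O–C13–C14–O–Sm chelate, the threo (13S,14S) arrangement. The step needs chemoselection for the two aldehydes, which SmI2 in THF without HMPA or a proton donor should secure because the ester, the isolated trisubstituted epoxide and the unconjugated alkenes are not reduced, and it needs the threo, trans-fused diastereomer, for which chelation is the only bias and which is therefore the acknowledged risk.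

Step 13
Reactants: 18 13-hydroxy lactone
Product: 19 13-O-triethylsilyl lactone
Conditions: TESCl, imidazole, DMAP (cat.), DMF, 0 °C to rt
Reagents that add atoms: chlorotriethylsilane CC[Si](Cl)(CC)CC
Why: Silylation of the C13 hydroxyl removes the only acidic proton so that the lactone can be enolised cleanly.

Step 14
Reactants: 19 13-O-triethylsilyl lactone
Product: 21 15-(dimethylaminomethyl) lactone (both C15 epimers), via lithium enolate 20 (not isolated)
Conditions: LiN(iPr)2, THF, −78 °C; then Me2N=CH2 I (Eschenmoser's salt), −78 °C to rt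
Reagents that add atoms: N,N-dimethylmethyleneiminium iodide C=[N+](C)C.[I-]
Why: Mannich reaction of the lactone enolate 20 (C15 is the only enolisable position) with Eschenmoser's salt installs the aminomethyl group, and the new C15 centre is a mixture that the next step erases.

Step 15
Reactants: 21 15-(dimethylaminomethyl) lactone
Product: 23 13-O-triethylsilyl α-methylene lactone, via ammonium iodide 22 (not isolated)
Conditions: MeI, MeOH, rt; then NaHCO3, CH2Cl2/H2O, rt
Reagents that add atoms: none
Why: Exhaustive N-methylation gives the ammonium salt 22, which should undergo E1cB (Hofmann-type) elimination with mild base to the exocyclic methylene.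

Step 16
Reactants: 23 13-O-triethylsilyl α-methylene lactone
Product: 24 13-deacetyl compound (1S,3S,4S,7E,11E,13S,14S)-3,4-epoxy-13-hydroxycembra-7,11,15(17)-trien-16,14-olide
Conditions: HF·pyridine, pyridine, THF, 0 °C
Reagents that add atoms: none
Why: Buffered fluoride desilylation should remove the triethylsilyl ether without conjugate addition to the α-methylene lactone or opening of the epoxide.

Step 17
Reactants: 24 13-deacetyl compound
Product: 25 target
Conditions: Ac2O, pyridine, DMAP (cat.), CH2Cl2, 0 °C to rt
Reagents that add atoms: acetic anhydride CC(=O)OC(C)=O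
Why: DMAP-catalysed acetylation of the secondary allylic C13 hydroxyl (nucleophilic acyl substitution) completes the target without touching any of the five stereocentres.

**Compound list**

1 | (2E,6E)-farnesol | OC/C=C(\C)CC/C=C(\C)CCC=C(C)C | starting material
2 | (2E,6E)-farnesyl acetate | CC(=O)OC/C=C(\C)CC/C=C(\C)CCC=C(C)C | intermediate
3 | (2E,6E,10E)-12-hydroxyfarnesyl acetate | CC(=O)OC/C=C(\C)CC/C=C(\C)CC/C=C(\C)CO | intermediate
4 | (2E,6E,10E)-12-(tert-butyldimethylsilyloxy)farnesyl acetate | CC(=O)OC/C=C(\C)CC/C=C(\C)CC/C=C(\C)CO[Si](C)(C)C(C)(C)C | intermediate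
5 | (2E,6E,10E)-12-(tert-butyldimethylsilyloxy)farnesol | OC/C=C(\C)CC/C=C(\C)CC/C=C(\C)CO[Si](C)(C)C(C)(C)C | intermediate
6 | (2S,3S)-epoxy alcohol, [(2S,3S)-3-[(3E,7E)-9-(tert-butyldimethylsilyloxy)-4,8-dimethylnona-3,7-dienyl]-3-methyloxiran-2-yl]methanol | OC[C@@H]1O[C@@]1(C)CC/C=C(\C)CC/C=C(\C)CO[Si](C)(C)C(C)(C)C | intermediate
7 | (S)-4-benzyloxazolidin-2-one | O=C1N[C@@H](Cc2ccccc2)CO1 | starting material
8 | methyl 4-chloro-4-oxobutanoate | COC(=O)CCC(Cl)=O | starting material
9 | succinate imide, methyl 4-[(4S)-4-benzyl-2-oxooxazolidin-3-yl]-4-oxobutanoate | COC(=O)CCC(=O)N1[C@@H](Cc2ccccc2)COC1=O | intermediate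
10 | epoxy triflate (trifluoromethanesulfonate of 6, 2S,3S) | FC(F)(F)S(=O)(=O)OC[C@@H]1O[C@@]1(C)CC/C=C(\C)CC/C=C(\C)CO[Si](C)(C)C(C)(C)C | intermediate
11 | sodium Z-enolate of 9 | COC(=O)C/C=C(\[O-])N1[C@@H](Cc2ccccc2)COC1=O.[Na+] | intermediate
12 | C1-alkylated imide (C1 S; epoxide 2S,3S; auxiliary 4S) | COC(=O)C[C@@H](C(=O)N1[C@@H](Cc2ccccc2)COC1=O)C[C@@H]1O[C@@]1(C)CC/C=C(\C)CC/C=C(\C)CO[Si](C)(C)C(C)(C)C | intermediate
13 | S-ethyl thioester (C14 thioester, C16 methyl ester, C13 silyl ether) | COC(=O)C[C@@H](C(=O)SCC)C[C@@H]1O[C@@]1(C)CC/C=C(\C)CC/C=C(\C)CO[Si](C)(C)C(C)(C)C | intermediate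
14 | C14 aldehyde silyl ether | COC(=O)C[C@@H](C=O)C[C@@H]1O[C@@]1(C)CC/C=C(\C)CC/C=C(\C)CO[Si](C)(C)C(C)(C)C | intermediate
15 | C14 aldehyde C13 alcohol | COC(=O)C[C@@H](C=O)C[C@@H]1O[C@@]1(C)CC/C=C(\C)CC/C=C(\C)CO | intermediate
16 | epoxy dialdehyde ester (C14 aldehyde, C13 enal, C16 methyl ester) | COC(=O)C[C@@H](C=O)C[C@@H]1O[C@@]1(C)CC/C=C(\C)CC/C=C(\C)C=O | intermediate
17 | samarium diolate (macrocyclic 13,14-bis(diiodosamarium) alkoxide, methyl ester intact) | COC(=O)C[C@@H]1C[C@@H]2O[C@@]2(C)CC/C=C(\C)CC/C=C(\C)[C@H](O[Sm](I)I)[C@H]1O[Sm](I)I | intermediate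
18 | 13-hydroxy lactone, (1S,3S,4S,7E,11E,13S,14S)-3,4-epoxy-13-hydroxycembra-7,11-dien-16,14-olide | C1C(=O)O[C@H]2[C@H]1C[C@@H]1O[C@@]1(C)CC/C=C(\C)CC/C=C(\C)[C@@H]2O | intermediate
19 | 13-O-triethylsilyl lactone | C1C(=O)O[C@H]2[C@H]1C[C@@H]1O[C@@]1(C)CC/C=C(\C)CC/C=C(\C)[C@@H]2O[Si](CC)(CC)CC | intermediate
20 | lithium enolate of 19 (C15=C16) | C1=C([O-])O[C@H]2[C@H]1C[C@@H]1O[C@@]1(C)CC/C=C(\C)CC/C=C(\C)[C@@H]2O[Si](CC)(CC)CC.[Li+] | intermediate
21 | 15-(dimethylaminomethyl) lactone (C15 epimers) | CN(C)CC1C(=O)O[C@H]2[C@H]1C[C@@H]1O[C@@]1(C)CC/C=C(\C)CC/C=C(\C)[C@@H]2O[Si](CC)(CC)CC | intermediate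
22 | ammonium iodide (N-methylated 21) | C[N+](C)(C)CC1C(=O)O[C@H]2[C@H]1C[C@@H]1O[C@@]1(C)CC/C=C(\C)CC/C=C(\C)[C@@H]2O[Si](CC)(CC)CC.[I-] | intermediate
23 | 13-O-triethylsilyl α-methylene lactone | C=C1C(=O)O[C@H]2[C@H]1C[C@@H]1O[C@@]1(C)CC/C=C(\C)CC/C=C(\C)[C@@H]2O[Si](CC)(CC)CC | intermediate
24 | 13-deacetyl compound, (1S,3S,4S,7E,11E,13S,14S)-3,4-epoxy-13-hydroxycembra-7,11,15(17)-trien-16,14-olide | C=C1C(=O)O[C@H]2[C@H]1C[C@@H]1O[C@@]1(C)CC/C=C(\C)CC/C=C(\C)[C@@H]2O | intermediate
25 | target | C=C1C(=O)O[C@H]2[C@H]1C[C@@H]1O[C@@]1(C)CC/C=C(\C)CC/C=C(\C)[C@@H]2OC(C)=O | target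

**Step count and risks**

Total steps: 17. Longest linear sequence: 16 steps (1 to 25 through steps 1–5 and 7–17); step 6 is a one-step side branch.

Steps most likely to fail:

1. Step 12. The coupling may proceed through the other face of the C13 ketyl (erythro diolate), so that the 13-epimer dominates. Intermolecular coupling may also compete if the dialdehyde accumulates. Fallback: setting out from 16, the cyclisation is run as before and the erythro product, the 13-epi hydroxy lactone F1 (13R,14S), is carried on instead of being discarded. A Mitsunobu reaction (PPh3, diisopropyl azodicarboxylate, 4-nitrobenzoic acid, toluene, 0 °C to rt) should invert C13 by SN2 and give the (13S)-4-nitrobenzoate F2. Brief methanolysis (K2CO3, MeOH, 0 °C) then comes back to 18. This replaces kinetic control in the coupling by a stereospecific substitution.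

2. Step 7. The hard triflate may O-alkylate the ambident imide enolate, or may decompose before the hindered enolate C-alkylates it. Fallback: setting out from 6, the order of bond formation at C1 is reversed, so that the awkward electrophile meets a small, reactive enolate and the auxiliary-controlled step uses an activated halide.
   - 6 is converted (I2, PPh3, imidazole, CH2Cl2, 0 °C) into the epoxy iodide F3.
   - The lithium enolate of allyl acetate (LiN(iPr)2, THF, −78 °C, then F3 and DMPU, to −30 °C) gives the allyl ester F4.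
   - Pd(PPh3)4 and morpholine (THF, rt) release the carboxylic acid F5 without any acid.
   - F5 is converted through its pivaloyl mixed anhydride (t-BuCOCl, Et3N, THF, −20 °C; then (R)-4-benzyloxazolidin-2-one, LiCl) into the imide F6.
   - Evans alkylation of F6 (NaN(SiMe3)2, THF, −78 °C; methyl bromoacetate) gives the alkylated imide F7. C1 is again S, because resident and incoming substituents have exchanged roles and the auxiliary is the enantiomer.
   - Thiolysis of F7 under the step 8 conditions comes back to 13.

3. Step 10. During desilylation the C14 carbonyl oxygen may take part in acid-promoted opening of the γ,δ-epoxide (bicyclic acetal formation), or C1 may enolise. Fallback: setting out from 13, the silyl ether is removed while C14 is still the robust thioester (HF·pyridine, pyridine, THF, 0 °C) to give the hydroxy thioester F8. MnO2 (CH2Cl2, rt) gives the enal thioester F9. The Fukuyama reduction (Et3SiH, 10% Pd/C or lead-poisoned Pd/CaCO3, acetone, rt) is then the last operation and comes back to 16, so that the epoxy aldehyde never meets fluoride or acid.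

Further compounds
F1 | step 12 | 13-epi hydroxy lactone, (1S,3S,4S,7E,11E,13R,14S)-3,4-epoxy-13-hydroxycembra-7,11-dien-16,14-olide | C1C(=O)O[C@H]2[C@H]1C[C@@H]1O[C@@]1(C)CC/C=C(\C)CC/C=C(\C)[C@H]2O
F2 | step 12 | (13S)-4-nitrobenzoate of the hydroxy lactone | C1C(=O)O[C@H]2[C@H]1C[C@@H]1O[C@@]1(C)CC/C=C(\C)CC/C=C(\C)[C@@H]2OC(=O)c1ccc(cc1)[N+](=O)[O-]
F3 | step 7 | epoxy iodide, (2R,3S)-2-(iodomethyl)-3-methyl-3-[(3E,7E)-9-(tert-butyldimethylsilyloxy)-4,8-dimethylnona-3,7-dienyl]oxirane | IC[C@@H]1O[C@@]1(C)CC/C=C(\C)CC/C=C(\C)CO[Si](C)(C)C(C)(C)C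
F4 | step 7 | allyl ester, allyl 3-[(2S,3S)-3-[(3E,7E)-9-(tert-butyldimethylsilyloxy)-4,8-dimethylnona-3,7-dienyl]-3-methyloxiran-2-yl]propanoate | C=CCOC(=O)CC[C@@H]1O[C@@]1(C)CC/C=C(\C)CC/C=C(\C)CO[Si](C)(C)C(C)(C)C
F5 | step 7 | carboxylic acid, 3-[(2S,3S)-3-[(3E,7E)-9-(tert-butyldimethylsilyloxy)-4,8-dimethylnona-3,7-dienyl]-3-methyloxiran-2-yl]propanoic acid | OC(=O)CC[C@@H]1O[C@@]1(C)CC/C=C(\C)CC/C=C(\C)CO[Si](C)(C)C(C)(C)C
F6 | step 7 | imide of F5 with (R)-4-benzyloxazolidin-2-one | O=C(CC[C@@H]1O[C@@]1(C)CC/C=C(\C)CC/C=C(\C)CO[Si](C)(C)C(C)(C)C)N1[C@H](Cc2ccccc2)COC1=O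
F7 | step 7 | alkylated imide (C1 S, auxiliary 4R) | COC(=O)C[C@@H](C(=O)N1[C@H](Cc2ccccc2)COC1=O)C[C@@H]1O[C@@]1(C)CC/C=C(\C)CC/C=C(\C)CO[Si](C)(C)C(C)(C)C
F8 | step 10 | hydroxy thioester (C14 thioester, C13 alcohol) | COC(=O)C[C@@H](C(=O)SCC)C[C@@H]1O[C@@]1(C)CC/C=C(\C)CC/C=C(\C)CO
F9 | step 10 | enal thioester (C14 thioester, C13 enal) | COC(=O)C[C@@H](C(=O)SCC)C[C@@H]1O[C@@]1(C)CC/C=C(\C)CC/C=C(\C)C=O
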